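**The question.** Find what share of its Sub the south-west flask keeps at 5.9 h. It gets less Sub than the north flask, with the same charges of Rgt and Cat.

| setting | north | north-west | south-west |
|---|---|---|---|
| Sub | 0.500 M | 0.500 M | 0.120 M |
| Rgt | 1.50 M | 1.50 M | 1.50 M |
| Cat | 0.0100 M | 0.0100 M | 0.0100 M |
| Prd |  | 0.150 M |  |
| time |  |  | 5.9 h |

| run | time / h | [Sub] / M |
|---|---|---|
| north run | 0.24 | 0.4864 |
| north run | 0.37 | 0.4790 |
| north run | 0.59 | 0.4694 |
| north run | 0.94 | 0.4502 |
| north run | 1.5 | 0.4182 |
| north run | 2.4 | 0.3734 |
| north run | 3.7 | 0.3172 |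
| north run | 5.9 | 0.2367 |
| north-west run | 0.24 | 0.4867 |
| north-west run | 0.37 | 0.4784 |
| north-west run | 0.59 | 0.4663 |
| north-west run | 0.94 | 0.4484 |
| north-west run | 1.5 | 0.4149 |
| north-west run | 2.4 | 0.3739 |
| north-west run | 3.7 | 0.3180 |
| north-west run | 5.9 | 0.2360 |

(standard deviation of a reading: 0.002 M)

- Sub in the south-west run at 5.9 h, as a share of the Sub charged

- Overall: Sub + Rgt -> Prd, with Cat as catalyst.
- Constant volume, constant temperature.
- The analysis sees a species whether free or bound.

**The ledger.** Open the books on Sub, the limiting reagent, charged at 0.500 M, less than the 1.50 M of Rgt. Enter the north flask at 5.9 h: cSub reads 0.2367 M, free or bound. Enter the other 263 mM as Prd. Debit the same amount from Rgt, so cRgt stands at 1237 mM. Close with the north-west flask: despite its added Prd, it reads 0.2360 M at 5.9 h, within the scatter of 0.002 M of the north reading.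

**Counting lifetimes.** Read two lifetimes from the north flask: 8.40 h up to 1.5 h, then 7.73 h. The later one is shorter, though Rgt has fallen. Assume first order in Rgt, whose charge is 1.50 M in each flask. Multiply each lifetime by its mean cRgt, giving 735 M·min at mean cSub 459 mM and 616 M·min at 327 mM. Extend that line to half the south-west charge, then divide by cRgt there. This gives 4.32 h, the mid-course Sub lifetime: elapsed time over the logarithm of the fall in cSub. Count 1.37 lifetimes, which leaves 25.5%, a rough figure given the scatter.

**The forecast.** It says 32%, above my count, on this ground: “Lower Sub should therefore react faster in relative terms.”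

**The result.** The south-west flask keeps 22.6%, a lifetime of 3.97 h against my 4.32 h.

    Cat + Sub ⇌ Cat.Sub, settled at all times (3.780 M⁻¹)
    Cat.Sub + Rgt → Prd + Cat + Byp (8.280 M⁻¹ h⁻¹)
    Cat + Z → X

**The poison.** In the south-west flask, Z takes 0.00299 M of Cat at once, leaving 70.1% of the charge working. This makes the Sub lifetime in the south-west flask longer than in the same flask without Z. Scale 3.97 h by that working share for the south-west flask without Z: it gives 2.78 h, so 12.0% of the Sub would remain at 5.9 h. The south-west run without Z keeps 11.4%, a lifetime of 2.72 h.

The runs were generated by integration from invented constants.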